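**Plan**
- Retrosynthesis: cut the phenol O‑benzyl group first, then the C3–CH2Ar bond of the lactone (α‑benzylation), then the ring bond C3–C4 of the γ‑lactone, which leaves the open‑chain 3‑(3,4,5‑trimethoxyphenyl)propyl diazoacetate 7.
- Enabling feature: lactone C4, the CH that carries the trimethoxybenzyl group, is in the open chain an unactivated prochiral CH2 five atoms from the acetate α‑carbon C3 (C3–C2(=O)–O1–C5H2–C4). A metal carbene at C3 can therefore insert into one of its two enantiotopic C–H bonds and close the five‑membered lactone ring.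
- Forward: acid 1 → alcohol 2 → bromoacetate 4 → diazoacetate 7 → lactone ring (the only ring made) → trans α‑benzylation with bromide 10 → hydrogenolysis of the benzyl ether.
- Stereochemistry: C4 (R) comes from catalyst control in the C–H insertion (chiral dirhodium carboxamidate); C3 (R) comes from substrate control, the lactone enolate being alkylated anti to the C4 substituent (trans).

Key step: step 4

Remark (assumption): Rh2(4R‑MPPIM)4 is taken to convert 3‑arylpropyl diazoacetates into the (R)‑lactone; if the lactone proves to be (S), the mirror‑image catalyst Rh2(4S‑MPPIM)4 is used in step 4 with no other change.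

**Step 1**
Reactants: 1 3‑(3,4,5‑trimethoxyphenyl)propanoic acid
Product: 2 3‑(3,4,5‑trimethoxyphenyl)propan‑1‑ol
Conditions: BH3·THF (1.5 equiv), THF, 0 °C to rt; aqueous work‑up
Reagents that add atoms: none
Why: Chemoselective borane reduction of a carboxylic acid to the primary alcohol through an acyloxyborane, which leaves the aryl methyl ethers untouched and creates no stereocentre.

**Step 2**
Reactants: 2 3‑(3,4,5‑trimethoxyphenyl)propan‑1‑ol; 3 bromoacetyl bromide
Product: 4 3‑(3,4,5‑trimethoxyphenyl)propyl bromoacetate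
Conditions: NaHCO3 (3 equiv), MeCN, 0 °C
Reagents that add atoms: none
Why: O‑acylation (nucleophilic acyl substitution) of the primary alcohol at the acyl bromide, which is far more electrophilic than the α‑bromide, with NaHCO3 as acid scavenger and no stereocentre involved.

**Step 3**
Reactants: 4 3‑(3,4,5‑trimethoxyphenyl)propyl bromoacetate
Product: 7 3‑(3,4,5‑trimethoxyphenyl)propyl diazoacetate, via N‑alkylated ditosylhydrazine 5 (not isolated), via glyoxylate tosylhydrazone 6 (not isolated)
Conditions: TsNHNHTs (2 equiv), DBU (5 equiv), THF, 0 °C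
Reagents that add atoms: N,N'‑ditosylhydrazine, Cc1ccc(cc1)S(=O)(=O)NNS(=O)(=O)c1ccc(C)cc1
Why: SN2 N‑alkylation of the sulfonylhydrazine by the α‑bromo ester followed by two base‑induced losses of sulfinate (a Bamford–Stevens‑type fragmentation through the tosylhydrazone) should give the diazoacetate under mild, non‑acidic conditions that the ester and the aryl ethers tolerate, with no stereocentre formed.

**Step 4**
Reactants: 7 3‑(3,4,5‑trimethoxyphenyl)propyl diazoacetate
Product: 8 (R)‑4‑(3,4,5‑trimethoxybenzyl)dihydrofuran‑2(3H)‑one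
Conditions: Rh2(4R‑MPPIM)4 (1 mol %; MPPIM = methyl (4R)‑2‑oxo‑1‑(3‑phenylpropanoyl)imidazolidine‑4‑carboxylate ligand, a carboxamidate‑bridged dimer of divalent rhodium), CH2Cl2, reflux, 7 added over 10 h by syringe pump
Reagents that add atoms: none
Why: The divalent rhodium carboxamidate expels N2 from 7 to give an electrophilic rhodium‑bound carbene at the acetate α‑carbon, which inserts through a concerted, asynchronous three‑centre transition state into a C–H bond of the central methylene of the propyl chain. The closest known reaction type is the enantioselective intramolecular C–H insertion of primary‑alkyl diazoacetates under chiral dirhodium carboxamidate catalysis, which is established for 3‑arylpropyl esters. The γ‑lactone closes in the 1,5‑insertion mode, in which the carbene carbon, the carbonyl carbon, the ester oxygen, the OCH2 carbon and the inserted CH form the five‑membered ring and the new C3–C4 bond is the ring‑closing bond. The single new stereocentre (C4, R) is set by catalyst control, the chiral pocket lined by the ester groups of the four imidazolidinone ligands selecting one of the two enantiotopic hydrogens of the prochiral CH2. The step needs site selectivity for this methylene over the O–CH2 hydrogens (deactivated by the ester oxygen and leading to a strained β‑lactone), over the benzylic hydrogens (six‑membered closure to a δ‑lactone) and over the electron‑rich arene (aromatic cycloaddition), and chemoselectivity over carbene dimerisation. The three‑atom spacer of the substrate, which puts only the central methylene within reach of a five‑ring closure, the low electrophilicity of the carboxamidate‑bound carbene and slow addition at high dilution should secure these.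

**Step 5**
Reactants: 9 [4‑(benzyloxy)‑3‑methoxyphenyl]methanol
Product: 10 1‑(benzyloxy)‑4‑(bromomethyl)‑2‑methoxybenzene
Conditions: PBr3 (0.4 equiv), Et2O, 0 °C; used at once without chromatography
Reagents that add atoms: phosphorus tribromide, BrP(Br)Br
Why: Conversion of the benzylic alcohol into the bromide through its phosphite ester (SN2‑type displacement by bromide) is fast at 0 °C and spares the benzyl and methyl aryl ethers, and the labile bromide is carried on directly.

**Step 6**
Reactants: 8 (R)‑4‑(3,4,5‑trimethoxybenzyl)dihydrofuran‑2(3H)‑one; 10 1‑(benzyloxy)‑4‑(bromomethyl)‑2‑methoxybenzene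
Product: 12 (3R,4R)‑3‑[4‑(benzyloxy)‑3‑methoxybenzyl]‑4‑(3,4,5‑trimethoxybenzyl)dihydrofuran‑2(3H)‑one, via lithium enolate 11 (not isolated)
Conditions: LiN(i‑Pr)2 (1.05 equiv), THF, −78 °C; then 10 (1.1 equiv), DMPU, −78 to −40 °C
Reagents that add atoms: none
Why: Kinetic deprotonation gives lithium enolate 11, whose SN2 alkylation by the reactive benzylic bromide should occur on the ring face anti to the C4 trimethoxybenzyl group, so that the new C3 stereocentre (R) is set trans to C4 by substrate control (diastereoselective lactone enolate alkylation) while the non‑acidic C4 centre is untouched.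

**Step 7**
Reactants: 12 (3R,4R)‑3‑[4‑(benzyloxy)‑3‑methoxybenzyl]‑4‑(3,4,5‑trimethoxybenzyl)dihydrofuran‑2(3H)‑one
Product: 13 (3R,4R)‑3‑(4‑hydroxy‑3‑methoxybenzyl)‑4‑(3,4,5‑trimethoxybenzyl)dihydrofuran‑2(3H)‑one
Conditions: H2 (1 atm), Pd/C (10 wt % Pd), EtOAc–EtOH, rt
Reagents that add atoms: none
Why: Catalytic hydrogenolysis of the benzyl aryl ether frees the phenol under neutral conditions that leave the lactone, the aryl methyl ethers and both stereocentres unchanged, since no base is present to epimerise C3.

**Compound list**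
1 | 3‑(3,4,5‑trimethoxyphenyl)propanoic acid | COc1cc(CCC(=O)O)cc(OC)c1OC | starting material
2 | 3‑(3,4,5‑trimethoxyphenyl)propan‑1‑ol | COc1cc(CCCO)cc(OC)c1OC | intermediate
3 | bromoacetyl bromide | BrCC(=O)Br | starting material
4 | 3‑(3,4,5‑trimethoxyphenyl)propyl bromoacetate | COc1cc(CCCOC(=O)CBr)cc(OC)c1OC | intermediate
5 | 3‑(3,4,5‑trimethoxyphenyl)propyl 2‑[1,2‑bis(4‑methylphenylsulfonyl)hydrazin‑1‑yl]acetate | COc1cc(CCCOC(=O)CN(NS(=O)(=O)c2ccc(C)cc2)S(=O)(=O)c2ccc(C)cc2)cc(OC)c1OC | intermediate
6 | 3‑(3,4,5‑trimethoxyphenyl)propyl 2‑[2‑(4‑methylphenylsulfonyl)hydrazinylidene]acetate | COc1cc(CCCOC(=O)C=NNS(=O)(=O)c2ccc(C)cc2)cc(OC)c1OC | intermediate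
7 | 3‑(3,4,5‑trimethoxyphenyl)propyl diazoacetate | COc1cc(CCCOC(=O)C=[N+]=[N-])cc(OC)c1OC | intermediate
8 | (R)‑4‑(3,4,5‑trimethoxybenzyl)dihydrofuran‑2(3H)‑one | O=C1C[C@@H](Cc2cc(OC)c(OC)c(OC)c2)CO1 | intermediate
9 | [4‑(benzyloxy)‑3‑methoxyphenyl]methanol | COc1cc(CO)ccc1OCc1ccccc1 | starting material
10 | 1‑(benzyloxy)‑4‑(bromomethyl)‑2‑methoxybenzene | COc1cc(CBr)ccc1OCc1ccccc1 | intermediate
11 | lithium enolate of 8, lithium (R)‑4‑(3,4,5‑trimethoxybenzyl)‑4,5‑dihydrofuran‑2‑olate | [Li]OC1=C[C@@H](Cc2cc(OC)c(OC)c(OC)c2)CO1 | intermediate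
12 | (3R,4R)‑3‑[4‑(benzyloxy)‑3‑methoxybenzyl]‑4‑(3,4,5‑trimethoxybenzyl)dihydrofuran‑2(3H)‑one | COc1cc(C[C@H]2C(=O)OC[C@@H]2Cc2cc(OC)c(OC)c(OC)c2)ccc1OCc1ccccc1 | intermediate
13 | (3R,4R)‑3‑(4‑hydroxy‑3‑methoxybenzyl)‑4‑(3,4,5‑trimethoxybenzyl)dihydrofuran‑2(3H)‑one | COc1cc(C[C@H]2C(=O)OC[C@@H]2Cc2cc(OC)c(OC)c(OC)c2)ccc1O | target

**Step count and risks**
Total steps: 7. Longest linear sequence: 6 (steps 1, 2, 3, 4, 6, 7); step 5 is a one‑step side branch.

Steps most likely to fail:

Step 4. The risks are incomplete discrimination between the two enantiotopic C–H bonds and diversion of the carbene into dimerisation, O–H insertion with adventitious water or attack on the electron‑rich arene. The fallback replaces carbene insertion by an auxiliary‑controlled enolate alkylation; it sets out from 1 and returns at 8. Acid 1 would be activated as its pivalic mixed anhydride (t‑BuCOCl, Et3N, THF, −20 °C) and coupled with (S)‑4‑benzyl‑1,3‑oxazolidin‑2‑one in the presence of LiCl to give the imide (4S)‑4‑benzyl‑3‑[3‑(3,4,5‑trimethoxyphenyl)propanoyl]‑1,3‑oxazolidin‑2‑one F1. Its sodium Z‑enolate (NaN(SiMe3)2, THF, −78 °C) should be alkylated by tert‑butyl bromoacetate on the face away from the benzyl group of the auxiliary to give tert‑butyl (3R)‑4‑[(4S)‑4‑benzyl‑2‑oxo‑1,3‑oxazolidin‑3‑yl]‑4‑oxo‑3‑(3,4,5‑trimethoxybenzyl)butanoate F2. LiBH4 (THF, H2O, 0 °C) would remove the auxiliary reductively to give the hydroxy ester tert‑butyl (3R)‑3‑(hydroxymethyl)‑4‑(3,4,5‑trimethoxyphenyl)butanoate F3, and CF3CO2H in CH2Cl2 would cleave the tert‑butyl ester and close the lactone to 8.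

Step 6. The risks are proton transfer between product and enolate followed by a second benzylation, ionisation and self‑condensation of the electron‑rich benzylic bromide, and erosion of the trans selectivity. The fallback replaces SN2 alkylation by aldol addition and reductive removal of the carbinol oxygen; it sets out from 8 and 9 and returns at 13. Alcohol 9 would be oxidised (MnO2, CH2Cl2, rt) to 4‑(benzyloxy)‑3‑methoxybenzaldehyde F4. The lithium enolate 11 of lactone 8 (LiN(i‑Pr)2, THF, −78 °C) would add to this aldehyde anti to the C4 substituent to give the aldol (3S,4R)‑3‑{[4‑(benzyloxy)‑3‑methoxyphenyl](hydroxy)methyl}‑4‑(3,4,5‑trimethoxybenzyl)dihydrofuran‑2(3H)‑one F5 as a mixture of carbinol epimers. This aldol is 3,4‑trans; its C3 descriptor differs from that of 12 only because the carbinol carbon takes a higher priority. Hydrogenolysis (H2, Pd/C, AcOH with a trace of HClO4) should then remove the benzylic hydroxyl and the benzyl ether together and give 13 directly.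

Step 3. The risks are incomplete fragmentation of the sulfonylhydrazine intermediates and loss of the diazo ester by acid‑promoted decomposition during purification or by hydrolysis under the basic conditions. The fallback builds the diazo group by diazo transfer and deacylation; it sets out from 2 and returns at 7. Alcohol 2 would be acetoacetylated with 2,2,6‑trimethyl‑4H‑1,3‑dioxin‑4‑one (xylene, 140 °C) to 3‑(3,4,5‑trimethoxyphenyl)propyl 3‑oxobutanoate F6. Regitz diazo transfer (4‑acetamidobenzenesulfonyl azide, Et3N, MeCN) would give 3‑(3,4,5‑trimethoxyphenyl)propyl 2‑diazo‑3‑oxobutanoate F7, and deacetylation with LiOH in aqueous MeCN would give 7.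

**Further compounds**
F1 | step 4 | (4S)‑4‑benzyl‑3‑[3‑(3,4,5‑trimethoxyphenyl)propanoyl]‑1,3‑oxazolidin‑2‑one | COc1cc(CCC(=O)N2[C@@H](Cc3ccccc3)COC2=O)cc(OC)c1OC
F2 | step 4 | tert‑butyl (3R)‑4‑[(4S)‑4‑benzyl‑2‑oxo‑1,3‑oxazolidin‑3‑yl]‑4‑oxo‑3‑(3,4,5‑trimethoxybenzyl)butanoate | COc1cc(C[C@H](CC(=O)OC(C)(C)C)C(=O)N2[C@@H](Cc3ccccc3)COC2=O)cc(OC)c1OC
F3 | step 4 | tert‑butyl (3R)‑3‑(hydroxymethyl)‑4‑(3,4,5‑trimethoxyphenyl)butanoate | COc1cc(C[C@H](CC(=O)OC(C)(C)C)CO)cc(OC)c1OC
F4 | step 6 | 4‑(benzyloxy)‑3‑methoxybenzaldehyde | COc1cc(C=O)ccc1OCc1ccccc1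
F5 | step 6 | (3S,4R)‑3‑{[4‑(benzyloxy)‑3‑methoxyphenyl](hydroxy)methyl}‑4‑(3,4,5‑trimethoxybenzyl)dihydrofuran‑2(3H)‑one, mixture of carbinol epimers | COc1cc(C(O)[C@H]2C(=O)OC[C@@H]2Cc2cc(OC)c(OC)c(OC)c2)ccc1OCc1ccccc1
F6 | step 3 | 3‑(3,4,5‑trimethoxyphenyl)propyl 3‑oxobutanoate | COc1cc(CCCOC(=O)CC(C)=O)cc(OC)c1OC
F7 | step 3 | 3‑(3,4,5‑trimethoxyphenyl)propyl 2‑diazo‑3‑oxobutanoate | COc1cc(CCCOC(=O)C(=[N+]=[N-])C(C)=O)cc(OC)c1OC
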